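**Numbering used throughout.** In the target, C1 is the ring carbon that bears the exocyclic CH2 (C7), C2 is the alkene CH, then C3 (OMe), C4 (OH), C5 (OBz), C6 (OH); "On" is the oxygen on Cn. The target is (3S,4R,5R,6R). Atoms of intermediates are called by these locants in all running text; the systematic names in the steps keep their own numbering.

Compounds: 1 bromo diene diol (starting material), 2 ketal, 3 oxirane, 4 bromo methoxy alcohol, 5 hydroxymethyl stannane (starting material), 6 ketal diol, 7 tetrol, 8 primary monobenzoate (formed in the flask), 9 target.

## The problem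

The target 9 has a single ring, the cyclohexene C1–C6 with the alkene at C1=C2, the one extra carbon C7 on C1 and an oxygen on each of C3, C4, C5, C6 and C7. C3–C6 are four contiguous stereocentres with O3/O4 trans, O4/O5 trans, O5/O6 cis and the two allylic oxygens O3 and O6 cis to each other across the alkene. Carbon–carbon bond making is minor, since only C1–C7 lies outside the ring, and the stereocentres can be relayed: a cis O5/O6 pair can send an oxirane to the opposite face of C3/C4, and trans opening at the allylic C3 then fixes both remaining centres. The hard part is that five oxygens play five roles, namely methyl ether (O3), free hydroxyl (O4), a benzoate (O5) flanked by free hydroxyls on both sides, free allylic hydroxyl (O6) and primary allylic benzoate (O7), so that a protecting-group answer would need three or four orthogonal groups on neighbouring secondary hydroxyls. The feature that allows the key step is the pattern C3(OMe)–C4(OH)–C5(O)–C6(O)–C1–C7(O) with C2 in the place of a ring oxygen, which is the pattern of a methyl β-galactopyranoside of the L-series: O5 is the equatorial member of the only cis-vicinal diol (O5/O6, with O6 pseudoaxial and allylic), O4–H has a trans neighbour on either side, and O7 is the only primary oxygen. The two benzoates therefore sit exactly on the two oxygens that are the most reactive by nature, so the unprotected tetrol 7 can be taken to 9 without any protecting group. The C3–OMe and C6–OH bonds are allylic to a trisubstituted alkene, so acid can ionise them and loss of methanol or water leads towards an arene, and the O5 benzoate can migrate to O4 or O6 under base. The last steps must therefore be mild and close to neutral.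

## Retrosynthesis

**9 ⇒ 7 (through 8).** The two ester bonds O5–C(=O)Ph and O7–C(=O)Ph are cut together. Cutting O3–CH3 instead would ask for methylation of one hydroxyl out of five with no innate bias. Cutting one ester at a time would hand the problem back to protecting groups. The precursor 7 has no acyl group and no protecting group, and holds all four stereocentres. The forward reaction must tell O7 (primary) and O5 (equatorial oxygen of the only cis-diol) from O4 and O6. It does so in one flask: a kinetic acylation of O7 gives 8, then an acylation at O5 that is catalysed by Ph2BOCH2CH2NH2 and is selective for the cis-diol.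

**7 ⇒ 6.** O5 and O6 are tied into an isopropylidene ketal. This ketal is not there to tell hydroxyls apart. It is the stereocontrol element of the earlier steps and falls off in one hydrolysis. The forward step must hydrolyse it without ionising the allylic C3–O and C6–O bonds.

**6 ⇒ 4 + 5.** The sp2–sp3 bond C1–C7 is cut. Carrying C7 from the start would put an electron-rich trisubstituted alkene in competition during epoxidation. As a bromide, C1 deactivates its own alkene, steers the oxidant to C3=C4, and is exchanged for carbon afterwards. The forward coupling of 4 with 5 must deliver C7 at the alcohol oxidation level and tolerate a free hydroxyl and allylic C–O bonds.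

**4 ⇒ 3.** The C3–OMe bond is cut; in the precursor O4 bridges C3 and C4 as an oxirane. Methylating one hydroxyl of a C3/C4 diol would again need differentiation. The oxirane does it by itself, since only its allylic terminus C3 is attacked. The forward methanolysis must be regioselective and proceed with inversion, which gives the trans O3/O4 pair and the cis O3/O6 pair.

**3 ⇒ 2.** The two oxirane C–O bonds are cut back to the C3=C4 alkene of the diene 2. A dihydroxylation at this alkene would give the wrong (cis) O3/O4 relation, whereas the oxirane stores the trans relation for the next step. The precursor 2 has two stereocentres fewer. The forward epoxidation must choose C3=C4 over the bromoalkene and the face anti to the ketal.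

**2 ⇒ 1.** The two ketal C–O bonds are cut to give the diol 1. All six ring carbons of 9 are the six carbons of 1: its C–Br carbon is C1, its two carbinol carbons are C6 and C5, and its two alkenes are C1=C2 and C3=C4. Compound 1 already carries the cis O5/O6 pair in the right absolute configuration, so the forward step only has to close the dioxolane.

## Roads not taken

Alternative 1: (the most obvious) cut the ring alkene C1=C2. The starting point would be the pentose D-xylose A1, and the forward key step is ring-closing metathesis of the diene A2 built from it. C2–C4 of A1 become C3–C5, C1 of A1 becomes C2, and C6 is created by adding a 2-metallated allyl alcohol unit to an aldehyde at C5 of A1. The chosen plan is better because here C6 must be set by an acyclic carbonyl addition with no dependable bias. Three neighbouring secondary hydroxyls of an open chain must also carry three different groups before the ring exists, with a benzoate that can walk along the chain. The step count is about twice as high.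

Alternative 2: cut the ring bond C1–C2 and the bond C1–C7. The forward key step is a Ferrier carbocyclization of the D-gluco enol ether A3 catalysed by Hg(OCOCF3)2, followed by dehydration to enone A4, Morita–Baylis–Hillman hydroxymethylation at C1 and reduction of the C6 ketone. The mapping is attractive: sugar C2–C4 are C3–C5, the anomeric carbon becomes C2, and the O5 benzoate can come from oxidative opening of a 4,6-O-benzylidene acetal. The chosen plan is better because hydride addition to enones of type A4 favours the equatorial alcohol, that is the C6 epimer, so the last stereocentre would have to be forced by hydroxyl-directed delivery. The acyloxy enone also aromatises easily by β-elimination under the basic dehydration and hydroxymethylation conditions, and about ten steps are needed.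

Alternative 3: a temporary oxygen bridge from C1 to C4. The oxanorbornene A5 would come from the Diels–Alder reaction of a furfuryl ester with a cyclic enediol carbonate (endo adduct). The forward key step is an SN2' methanolysis: attack at C3 anti to the bridge, the alkene shifts to C1=C2, and the C1–O bond breaks to leave O4–H. This sets the trans O3/O4 pair in one stroke. The chosen plan is better because A5 forms as a racemate. The C7-bearing bridgehead removes the mirror plane on which catalytic desymmetrisation of such bicycles depends, so a resolution would be needed. Furan cycloadditions of this kind are also reversible and give endo/exo mixtures, and the opening would have to choose between two bridgehead C–O bonds.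

Key step: step 6

Assumption: diol 1, produced on scale by whole-cell dioxygenation of the parent bromoarene, is taken as a catalogue compound; its (1S,2S) configuration is the one needed at C5 and C6.

## Steps

Step 1
Reactants: 1 (1S,2S)-3-bromocyclohexa-3,5-diene-1,2-diol
Product: 2 (3aS,7aS)-4-bromo-2,2-dimethyl-3a,7a-dihydro-1,3-benzodioxole
Conditions: 2,2-dimethoxypropane, TsOH·H2O (cat.), CH2Cl2, 0 °C to rt; used at once
Reagents that add atoms: 2,2-dimethoxypropane, COC(C)(C)OC
Why: Acid-catalysed transketalisation of the cis-1,2-diol gives the cis-fused dioxolane; it masks O5/O6 and makes the syn face of the diene the hindered one for step 2. No stereocentre is touched.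

Step 2
Reactants: 2 (3aS,7aS)-4-bromo-2,2-dimethyl-3a,7a-dihydro-1,3-benzodioxole
Product: 3 (3aS,5aR,6aR,6bS)-4-bromo-2,2-dimethyl-3a,5a,6a,6b-tetrahydrooxireno[2,3-e][1,3]benzodioxole (the C3–C4 oxirane, oxygen anti to the dioxolane)
Conditions: mCPBA, NaHCO3, CH2Cl2, 0 °C to rt
Reagents that add atoms: mCPBA (3-chloroperoxybenzoic acid), OOC(=O)c1cccc(Cl)c1
Why: Prilezhaev epoxidation should take the C3=C4 alkene, which is more electron-rich than the bromine-bearing C1=C2, from the face opposite to the cis-fused dioxolane. This fixes C4 (O4 anti to O5) and prepares C3 for inversion.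

Step 3
Reactants: 3 (3aS,5aR,6aR,6bS)-4-bromo-2,2-dimethyl-3a,5a,6a,6b-tetrahydrooxireno[2,3-e][1,3]benzodioxole
Product: 4 (3aS,4R,5S,7aS)-7-bromo-5-methoxy-2,2-dimethyl-3a,4,5,7a-tetrahydro-1,3-benzodioxol-4-ol
Conditions: MeOH–CH2Cl2, (±)-camphor-10-sulfonic acid (10 mol %), 0 °C to rt
Reagents that add atoms: methanol, CO
Why: Acid-catalysed, SN2-type opening of a vinyl oxirane by an alcohol: attack is expected at the allylic carbon C3 (better stabilised and less hindered than C4 beside the dioxolane) with inversion. This gives O3 trans to O4 and cis to O6; the bromine on the alkene disfavours a free allyl cation, so C3 should not scramble.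

Step 4
Reactants: 4 (3aS,4R,5S,7aS)-7-bromo-5-methoxy-2,2-dimethyl-3a,4,5,7a-tetrahydro-1,3-benzodioxol-4-ol; 5 (tributylstannyl)methanol
Product: 6 (3aS,4R,5S,7aR)-7-(hydroxymethyl)-5-methoxy-2,2-dimethyl-3a,4,5,7a-tetrahydro-1,3-benzodioxol-4-ol
Conditions: Pd(PPh3)4 (5 mol %), 1,4-dioxane, 100 °C
Reagents that add atoms: none
Why: Stille cross-coupling of the alkenyl bromide with the hydroxymethyl stannane forms C1–C7 directly at the alcohol oxidation level. Zerovalent palladium inserts into the sp2 C–Br bond far faster than it ionises the allylic ether or ketal C–O bonds, and the free O4–H is tolerated.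

Step 5
Reactants: 6 (3aS,4R,5S,7aR)-7-(hydroxymethyl)-5-methoxy-2,2-dimethyl-3a,4,5,7a-tetrahydro-1,3-benzodioxol-4-ol
Product: 7 (1S,2R,3R,6S)-4-(hydroxymethyl)-6-methoxycyclohex-4-ene-1,2,3-triol
Conditions: AcOH–H2O (4:1), 40 °C
Reagents that add atoms: none
Why: Mild aqueous acid hydrolysis of the isopropylidene ketal; acetic acid should be too weak to ionise the allylic C3–OMe and C6–OH bonds, so the four stereocentres stay as set.

Step 6
Reactants: 7 (1S,2R,3R,6S)-4-(hydroxymethyl)-6-methoxycyclohex-4-ene-1,2,3-triol
Product: 9 [(3S,4R,5R,6R)-5-(benzoyloxy)-4,6-dihydroxy-3-methoxycyclohex-1-en-1-yl]methyl benzoate (CNP0349013.6), via primary monobenzoate 8 (not isolated)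
Conditions: BzCl (1.05 equiv), 2,4,6-collidine, MeCN, −40 °C; then Ph2BOCH2CH2NH2 (10 mol %), i-Pr2NEt, BzCl (1.2 equiv), 0 °C to rt
Reagents that add atoms: benzoyl chloride, O=C(Cl)c1ccccc1
Why: Stage one is a kinetic acylation: at −40 °C with the hindered base 2,4,6-collidine the acid chloride should react with the unhindered primary allylic O7–H of 7 much faster than with any secondary hydroxyl, which gives 8 in the flask. In stage two the catalyst Ph2BOCH2CH2NH2 condenses reversibly with the only cis-vicinal diol of 8 (O5–H equatorial, O6–H pseudoaxial) to give an anionic four-coordinate borinate whose oxygens are far more nucleophilic than free hydroxyls; benzoylation then takes place at the equatorial O5, and the monoester leaves boron because it can no longer chelate. The closest known reaction types are the low-temperature acid chloride–collidine acylation of primary alcohols in polyols and the borinic-acid-catalysed O-3 acylation of the 3,4-cis-diol of galacto- and fucopyranosides that carry a free O-2–H. No ring is closed and no stereocentre is formed or touched. The step needs site selectivity among four hydroxyls: O7 is secured by being the only primary one and O5 by being the equatorial member of the only cis-diol; O4–H stays free because both its neighbours (C3–OMe, C5–O) are trans and offer no five-membered chelate, and O6–H stays free because it is pseudoaxial, allylic and next to the substituted C1. The conditions are cold and nearly neutral, so that the allylic C–O bonds should not ionise and the new O5 benzoate should not migrate.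

## Compound list

1 | (1S,2S)-3-bromocyclohexa-3,5-diene-1,2-diol | O[C@H]1[C@@H](O)C=CC=C1Br | starting material
2 | (3aS,7aS)-4-bromo-2,2-dimethyl-3a,7a-dihydro-1,3-benzodioxole | CC1(C)O[C@H]2[C@@H](O1)C=CC=C2Br | intermediate
3 | (3aS,5aR,6aR,6bS)-4-bromo-2,2-dimethyl-3a,5a,6a,6b-tetrahydrooxireno[2,3-e][1,3]benzodioxole (oxirane anti to the dioxolane) | CC1(C)O[C@H]2[C@@H](O1)[C@@H]3O[C@@H]3C=C2Br | intermediate
4 | (3aS,4R,5S,7aS)-7-bromo-5-methoxy-2,2-dimethyl-3a,4,5,7a-tetrahydro-1,3-benzodioxol-4-ol | CC1(C)O[C@H]2[C@@H](O1)[C@H](O)[C@@H](OC)C=C2Br | intermediate
5 | (tributylstannyl)methanol | CCCC[Sn](CCCC)(CCCC)CO | starting material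
6 | (3aS,4R,5S,7aR)-7-(hydroxymethyl)-5-methoxy-2,2-dimethyl-3a,4,5,7a-tetrahydro-1,3-benzodioxol-4-ol | CC1(C)O[C@H]2[C@@H](O1)[C@H](O)[C@@H](OC)C=C2CO | intermediate
7 | (1S,2R,3R,6S)-4-(hydroxymethyl)-6-methoxycyclohex-4-ene-1,2,3-triol | CO[C@H]1C=C(CO)[C@@H](O)[C@@H](O)[C@@H]1O | intermediate
8 | [(3S,4S,5R,6R)-4,5,6-trihydroxy-3-methoxycyclohex-1-en-1-yl]methyl benzoate | CO[C@H]1C=C(COC(=O)c2ccccc2)[C@@H](O)[C@@H](O)[C@@H]1O | intermediate
9 | [(3S,4R,5R,6R)-5-(benzoyloxy)-4,6-dihydroxy-3-methoxycyclohex-1-en-1-yl]methyl benzoate (CNP0349013.6) | CO[C@H]1C=C(COC(=O)c2ccccc2)[C@@H](O)[C@@H](OC(=O)c2ccccc2)[C@@H]1O | target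

## Step count and least certain steps

Total: 6 steps. Longest linear sequence: 6 steps (1 to 9).

**Step 6 (key step).** What may go wrong is benzoylation at the wrong hydroxyl (O4–H or O6–H) or double acylation of the diol, because only rate differences and a reversible catalyst–diol complex separate four hydroxyls. The O5 benzoate may also migrate to O4 or O6 under the amine base. The fallback replaces innate selectivity by protecting-group control; it sets out from 6 and comes back at 9. The primary hydroxyl of 6 is benzoylated (BzCl, pyridine, −20 °C) to the ketal 7-O-benzoate F1. The one remaining hydroxyl, O4–H, is silylated (TBSOTf, 2,6-lutidine) to the 4-O-silyl ether F2. The dioxolane is hydrolysed (AcOH–H2O) to the 5,6-diol F3. The diol is benzoylated at its equatorial O5 through the dibutylstannylene acetal (Bu2SnO, then BzCl) to the silylated dibenzoate F4. Removal of the silyl group (HF·pyridine) then gives 9.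

**Step 4.** What may go wrong is slow transfer of the hydroxymethyl group from tin at a hindered, oxygen-flanked alkenyl bromide. Butyl transfer, protodebromination and homocoupling could then compete. The fallback replaces the sp2–sp3 coupling by carbonylation and reduction; it sets out from 4 and comes back at 6. Methoxycarbonylation of 4 catalysed by Pd(OAc)2 and PPh3 (CO, MeOH, Et3N) gives the methyl ester F5, and reduction with i-Bu2AlH gives 6.

**Step 5.** What may go wrong is acid-promoted ionisation at the allylic C3–OMe or C6–O bond of 6, whose trisubstituted alkene stabilises an allyl cation. This would lead to epimerisation, solvolysis or aromatisation by loss of methanol and water. The fallback changes the order so that the ketal is removed while bromine still deactivates the alkene; it sets out from 4 and comes back at 7. Hydrolysis of the dioxolane of 4 gives the bromo triol F6, which is then coupled with 5 under the conditions of step 4 to give 7.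

## Further compounds

F1 | step 6 | [(3aR,6S,7R,7aS)-7-hydroxy-6-methoxy-2,2-dimethyl-3a,6,7,7a-tetrahydro-1,3-benzodioxol-4-yl]methyl benzoate | CC1(C)O[C@H]2[C@@H](O1)[C@H](O)[C@@H](OC)C=C2COC(=O)c1ccccc1
F2 | step 6 | [(3aR,6S,7R,7aR)-7-[(tert-butyldimethylsilyl)oxy]-6-methoxy-2,2-dimethyl-3a,6,7,7a-tetrahydro-1,3-benzodioxol-4-yl]methyl benzoate | CC1(C)O[C@H]2[C@@H](O1)[C@H](O[Si](C)(C)C(C)(C)C)[C@@H](OC)C=C2COC(=O)c1ccccc1
F3 | step 6 | [(3S,4S,5R,6R)-4-[(tert-butyldimethylsilyl)oxy]-5,6-dihydroxy-3-methoxycyclohex-1-en-1-yl]methyl benzoate | CO[C@H]1C=C(COC(=O)c2ccccc2)[C@@H](O)[C@@H](O)[C@@H]1O[Si](C)(C)C(C)(C)C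
F4 | step 6 | [(3S,4R,5R,6R)-5-(benzoyloxy)-4-[(tert-butyldimethylsilyl)oxy]-6-hydroxy-3-methoxycyclohex-1-en-1-yl]methyl benzoate | CO[C@H]1C=C(COC(=O)c2ccccc2)[C@@H](O)[C@@H](OC(=O)c2ccccc2)[C@@H]1O[Si](C)(C)C(C)(C)C
F5 | step 4 | methyl (3aR,6S,7R,7aS)-7-hydroxy-6-methoxy-2,2-dimethyl-3a,6,7,7a-tetrahydro-1,3-benzodioxole-4-carboxylate | CC1(C)O[C@H]2[C@@H](O1)[C@H](O)[C@@H](OC)C=C2C(=O)OC
F6 | step 5 | (1S,2S,3S,6S)-4-bromo-6-methoxycyclohex-4-ene-1,2,3-triol | CO[C@H]1C=C(Br)[C@@H](O)[C@@H](O)[C@@H]1O
A1 | alternative 1 | D-xylose (open-chain form) | O=C[C@H](O)[C@@H](O)[C@H](O)CO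
A2 | alternative 1 | (3R,4R,5R,6S)-4-(benzoyloxy)-3,5-dihydroxy-6-methoxy-2-methylideneoct-7-en-1-yl benzoate | C=C[C@H](OC)[C@@H](O)[C@H](OC(=O)c1ccccc1)[C@H](O)C(=C)COC(=O)c1ccccc1
A3 | alternative 2 | methyl 4-O-benzoyl-3-O-(tert-butyldimethylsilyl)-6-deoxy-2-O-methyl-α-D-xylo-hex-5-enopyranoside | C=C1O[C@H](OC)[C@H](OC)[C@@H](O[Si](C)(C)C(C)(C)C)[C@@H]1OC(=O)c1ccccc1
A4 | alternative 2 | (4S,5R,6S)-6-(benzoyloxy)-5-[(tert-butyldimethylsilyl)oxy]-4-methoxycyclohex-2-en-1-one | CO[C@H]1C=CC(=O)[C@@H](OC(=O)c2ccccc2)[C@@H]1O[Si](C)(C)C(C)(C)C
A5 | alternative 3 | [(1R,2S,3S,4R)-2,3-(carbonyldioxy)-7-oxabicyclo[2.2.1]hept-5-en-1-yl]methyl benzoate (endo carbonate) | O=C(OC[C@@]12C=C[C@@H](O1)[C@@H]3OC(=O)O[C@H]23)c1ccccc1
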